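Follow the target through a fill and a drain, and keep its lifetime in view.

    reagent in the reaction phase ⇌ reagent in the second phase, rate k1*([reagent in the reaction phase] - [reagent in the second phase]/K1) per volume of the first phase (K1 = 1.1, k1 = 8.9 × 10⁻⁵ s⁻¹)
    starting material + reagent in the reaction phase → target (k2 = 8.6 × 10⁻⁴ M⁻¹ s⁻¹)
    target ⇌ product in the second phase, rate k3*([target] - [product in the second phase]/K3) per volume of the first phase (K3 = 0.65, k3 = 0.0021 s⁻¹)
    target → decomposed product (k4 = 5.3 × 10⁻⁵ s⁻¹)
    reagent in the reaction phase + target → over-reaction product (k5 = 0.0034 M⁻¹ s⁻¹)
    reagent in the reaction phase → decomposed reagent (k6 = 1.5 × 10⁻⁵ s⁻¹)

starting material 0.056 M; reagent in the second phase 0.0504 M; time 6.0 h; volume of the second phase over the first 1.0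

- amounts and yields of target count product in the second phase too
- in the second phase: reagent in the second phase, product in the second phase; everything else is in the first
- charges count per volume of the first phase; a concentration in a rate is the amount of a species over the volume of its own phase; every rate counts per litre of the first phase
- run time (flask): 6.0 h

- target and product in the second phase together at 6.0 h, in percent of the starting material charged
- the change that raises the amount of target and product in the second phase together at 6.0 h, in percent of the starting material charged most ("none" if none brings more than 2 percentage points) (red / teal / grey / none)
- amount of target and product in the second phase together at 6.0 h, in percent of the starting material charged, after teal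

Target and product in the second phase exchange within 3.13 min, far shorter than the feed time 1.63 h at which the reagent relaxes between the phases. So I pool the two forms as one store; red shortens the exchange time and leaves the feed time as it is. For [reagent in the reaction phase] I split the charge by the partition ratio, then scale by the transfer coefficient's share of transfer plus use by steps of reaction and decay, which gives a working level of 0.0140 M.

The pool lifetime, meaning the pooled store per reaction-phase target over the pseudo-first-order loss to decomposition and over-reaction, is then 4.55 h. At the early end the store grows at the making rate. At the late end it stands at making rate times lifetime, a balance level of 19.8 % of the charge with starting material held as charged. Joining the ends by an exponential rise that starts after the feed time, 0.959 lifetimes long, I get 12.2 %.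

In my reckoning teal doubles the working level and shortens the lifetime to 3.09 h, and I get 20.3 %. I leave grey unreckoned, so teal is my choice with that gap open.

The forecast gives 11.9 %, names teal and gives 16.8 % after it, calling the flask “close to a plateau where formation balances over-reaction and decomposition”. Its teal figure stands below mine.

The simulation gives 11.6 %, with teal best at 16.3 %: a gain of 4.7 percentage points, against 1 point for grey and 0.022 points for red. My teal figure of 20.3 % stands above that flask's 16.3 %.

With the readings at 6.00 h, 0.0124 M of reagent in the reaction phase gives this flask a lifetime of 4.82 h, and with 80 % of starting material left, a balance level of 14.8 %, above the 11.6 % it holds. The neighbouring flask charges 0.034 M of starting material. Its working level is 0.0160 M, its lifetime 4.26 h, and the joined reckoning gives 13.6 %. That neighbouring flask reads 0.0148 M of reagent in the reaction phase and 12.5 % of target and product in the second phase together.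

The constants are made up.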